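**Plan**
- Retrosynthesis: the pyran ring of the chromene is cut first, at O1–C8a and at C3=C4, giving a 4-fluoro-5-vinylbenzophenone and 2-methylbut-3-en-2-ol. The aryl–C(=O) bond is cut next (ring B aryllithium plus ring A aldehyde), then the ring A aryl–prenyl bond.
- Forward: ring A aldehyde by MOM protection and Stille prenylation; ring B bromostyrene by MOM protection and Wittig methylenation; the two are joined by Br/Li exchange and addition, then oxidised to the benzophenone. The pyran ring is closed last, and both MOM groups are then removed.
- Enabling feature: in ring B the carbon that becomes C8a carries fluorine para to the benzophenone carbonyl carbon, so it accepts an alkoxide by addition–elimination. Its ortho neighbour C4a already carries C4 as a vinyl CH, which fixes the linear 6-acyl-7-oxy chromene pattern.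
- Helpers: fluorine leaves in the key step, the two terminal CH2 groups leave as ethene, and the MOM groups leave at the end.
- Stereochemistry: the target has no stereocentre. The C3=C4 olefin is cis by ring constraint, and the racemic carbinol centre of step 5 is erased in step 6.

Key step: step 7

Remark on the chemistry: 2-bromo-3-hydroxybenzaldehyde and 5-bromo-2-fluoro-4-hydroxybenzaldehyde are taken as catalogue compounds.

**Step 1**
Reactants: 1 2-bromo-3-hydroxybenzaldehyde
Product: 2 2-bromo-3-(methoxymethoxy)benzaldehyde
Conditions: MOMCl, i-Pr2NEt, CH2Cl2, 0 °C to rt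
Reagents that add atoms: chloromethyl methyl ether (MOMCl), COCCl
Why: O-alkylation of the phenol by the reactive α-chloro ether (Williamson-type MOM protection) should proceed under mild amine base and leave the aldehyde and the C–Br bond untouched.

**Step 2**
Reactants: 2 2-bromo-3-(methoxymethoxy)benzaldehyde; 3 tributyl(3-methylbut-2-en-1-yl)stannane
Product: 4 3-(methoxymethoxy)-2-(3-methylbut-2-en-1-yl)benzaldehyde
Conditions: Pd(PPh3)4 (5 mol %), DMF, 90 °C
Reagents that add atoms: none
Why: Stille cross-coupling, in which the C–Br bond activated by the ortho formyl group adds oxidatively to zerovalent palladium, the prenyl group is transferred from tin, and reductive elimination at the less substituted allyl terminus should give the linear prenyl arene with CHO and MOM tolerated.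

**Step 3**
Reactants: 5 5-bromo-2-fluoro-4-hydroxybenzaldehyde
Product: 6 5-bromo-2-fluoro-4-(methoxymethoxy)benzaldehyde
Conditions: MOMCl, i-Pr2NEt, CH2Cl2, 0 °C to rt
Reagents that add atoms: chloromethyl methyl ether (MOMCl), COCCl
Why: MOM protection (Williamson-type O-alkylation) of the acidic para-formyl phenol should be clean because the hindered amine base does not attack the activated C–F bond.

**Step 4**
Reactants: 6 5-bromo-2-fluoro-4-(methoxymethoxy)benzaldehyde
Product: 7 1-bromo-5-ethenyl-4-fluoro-2-(methoxymethoxy)benzene
Conditions: Ph3PCH3Br (1.2 equiv), NaN(SiMe3)2 (1.15 equiv), THF, 0 °C; then 6, 0 °C to rt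
Reagents that add atoms: methyltriphenylphosphonium bromide, C[P+](c1ccccc1)(c1ccccc1)c1ccccc1.[Br-]
Why: Wittig methylenation by the preformed non-stabilised ylide is fast at 0 °C and, with no free base left, should not touch the activated C–F bond, the C–Br bond or the MOM ether.

**Step 5**
Reactants: 7 1-bromo-5-ethenyl-4-fluoro-2-(methoxymethoxy)benzene; 4 3-(methoxymethoxy)-2-(3-methylbut-2-en-1-yl)benzaldehyde
Product: 10 [5-ethenyl-4-fluoro-2-(methoxymethoxy)phenyl][3-(methoxymethoxy)-2-(3-methylbut-2-en-1-yl)phenyl]methanol (racemic), via aryllithium 8 (not isolated), via lithium alkoxide 9 (not isolated)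
Conditions: n-BuLi (1.05 equiv), THF, −78 °C, 10 min; then 4, −78 °C; sat. aq NH4Cl
Reagents that add atoms: none
Why: Bromine–lithium exchange at −78 °C should outrun both addition of n-BuLi to the styrene and ring deprotonation, and the MOM-chelated aryllithium (no fluorine ortho to lithium, hence no aryne) adds 1,2 to aldehyde 4; the carbinol stereocentre forms as a racemate and is erased in step 6.

**Step 6**
Reactants: 10 [5-ethenyl-4-fluoro-2-(methoxymethoxy)phenyl][3-(methoxymethoxy)-2-(3-methylbut-2-en-1-yl)phenyl]methanol
Product: 11 [5-ethenyl-4-fluoro-2-(methoxymethoxy)phenyl][3-(methoxymethoxy)-2-(3-methylbut-2-en-1-yl)phenyl]methanone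
Conditions: MnO2 (activated, excess), CH2Cl2, rt
Reagents that add atoms: none
Why: MnO2 oxidation of the doubly benzylic secondary alcohol should give the benzophenone under neutral heterogeneous conditions that spare the vinyl and prenyl olefins, the MOM acetals and the C–F bond, and it removes the only stereocentre.

**Step 7**
Reactants: 11 [5-ethenyl-4-fluoro-2-(methoxymethoxy)phenyl][3-(methoxymethoxy)-2-(3-methylbut-2-en-1-yl)phenyl]methanone; 12 2-methylbut-3-en-2-ol
Product: 14 [7-(methoxymethoxy)-2,2-dimethyl-2H-chromen-6-yl][3-(methoxymethoxy)-2-(3-methylbut-2-en-1-yl)phenyl]methanone, via aryl ether 13 (not isolated)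
Conditions: 12 (1.3 equiv), KH (1.2 equiv), 18-crown-6 (10 mol %), THF, 0 to 40 °C; AcOH to neutral, volatiles removed, toluene (0.005 M), second-generation Grubbs catalyst RuCl2(PCy3)(H2IMes)(=CHPh) (5 mol %), 60 °C, Ar purge
Reagents that add atoms: none
Why: The potassium alkoxide of 12 adds to C4 of the fluorinated ring of 11 (the future C8a), giving a Meisenheimer anion whose charge is delocalised onto the para benzophenone carbonyl, and loss of fluoride forms the O1–C8a bond of ether 13 (addition–elimination SNAr, the known displacement of para-acyl aryl fluorides by alkoxides). After neutralisation the ruthenium alkylidene takes the ring B vinyl group and the vinyl group of the new ether through a [2+2]/retro-[2+2] sequence that expels ethene and forms C3=C4 (ring-closing olefin metathesis of a 2-vinylaryl allyl ether to a 2H-chromene, a known reaction type). The pyran ring thus closes as a six-membered ring by metathesis across two terminal olefins held 1,6 to each other, helped by the gem-dimethyl group, and the ring forces the new olefin to be cis. No stereocentre is formed. The step needs site selectivity in the substitution, secured because 11 has a single C–F bond activated by the para carbonyl while the ketone cannot enolise and the MOM acetals are inert to base, and chemoselectivity in the metathesis, secured because the trisubstituted prenyl olefin reacts far more slowly than the two terminal olefins at high dilution once surplus 12 has been evaporated. The vinyl group ortho to fluorine fixes the linear 6-acyl-7-oxy chromene regiochemistry, which a phenol-based annulation would not guarantee.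

**Step 8**
Reactants: 14 [7-(methoxymethoxy)-2,2-dimethyl-2H-chromen-6-yl][3-(methoxymethoxy)-2-(3-methylbut-2-en-1-yl)phenyl]methanone
Product: 15 cudraphenone A, (7-hydroxy-2,2-dimethyl-2H-chromen-6-yl)[3-hydroxy-2-(3-methylbut-2-en-1-yl)phenyl]methanone
Conditions: p-TsOH·H2O (20 mol %), MeOH, 40 °C
Reagents that add atoms: none
Why: Acid-catalysed transacetalisation to methanol should cleave both MOM ethers (the one ortho to the ketone fastest), and dilute acid near room temperature is chosen so that neither the ortho-prenyl phenol closes to a chroman nor the chromene olefin adds methanol; the target has no stereocentre.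

**Compound list**
1 | 2-bromo-3-hydroxybenzaldehyde | O=Cc1cccc(O)c1Br | starting material
2 | 2-bromo-3-(methoxymethoxy)benzaldehyde | O=Cc1cccc(OCOC)c1Br | intermediate
3 | tributyl(3-methylbut-2-en-1-yl)stannane | CCCC[Sn](CCCC)(CCCC)CC=C(C)C | starting material
4 | 3-(methoxymethoxy)-2-(3-methylbut-2-en-1-yl)benzaldehyde | O=Cc1cccc(OCOC)c1CC=C(C)C | intermediate
5 | 5-bromo-2-fluoro-4-hydroxybenzaldehyde | O=Cc1cc(Br)c(O)cc1F | starting material
6 | 5-bromo-2-fluoro-4-(methoxymethoxy)benzaldehyde | O=Cc1cc(Br)c(OCOC)cc1F | intermediate
7 | 1-bromo-5-ethenyl-4-fluoro-2-(methoxymethoxy)benzene | C=Cc1cc(Br)c(OCOC)cc1F | intermediate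
8 | [5-ethenyl-4-fluoro-2-(methoxymethoxy)phenyl]lithium (not isolated) | [Li]c1cc(C=C)c(F)cc1OCOC | intermediate
9 | lithium alkoxide of carbinol 10 (not isolated) | [Li]OC(c1cccc(OCOC)c1CC=C(C)C)c1cc(C=C)c(F)cc1OCOC | intermediate
10 | [5-ethenyl-4-fluoro-2-(methoxymethoxy)phenyl][3-(methoxymethoxy)-2-(3-methylbut-2-en-1-yl)phenyl]methanol, racemic | OC(c1cccc(OCOC)c1CC=C(C)C)c1cc(C=C)c(F)cc1OCOC | intermediate
11 | [5-ethenyl-4-fluoro-2-(methoxymethoxy)phenyl][3-(methoxymethoxy)-2-(3-methylbut-2-en-1-yl)phenyl]methanone | O=C(c1cccc(OCOC)c1CC=C(C)C)c1cc(C=C)c(F)cc1OCOC | intermediate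
12 | 2-methylbut-3-en-2-ol | C=CC(C)(C)O | starting material
13 | [5-ethenyl-2-(methoxymethoxy)-4-[(2-methylbut-3-en-2-yl)oxy]phenyl][3-(methoxymethoxy)-2-(3-methylbut-2-en-1-yl)phenyl]methanone (not isolated) | O=C(c1cccc(OCOC)c1CC=C(C)C)c1cc(C=C)c(OC(C)(C)C=C)cc1OCOC | intermediate
14 | [7-(methoxymethoxy)-2,2-dimethyl-2H-chromen-6-yl][3-(methoxymethoxy)-2-(3-methylbut-2-en-1-yl)phenyl]methanone | O=C(c1cccc(OCOC)c1CC=C(C)C)c1cc2c(cc1OCOC)OC(C)(C)C=C2 | intermediate
15 | cudraphenone A, (7-hydroxy-2,2-dimethyl-2H-chromen-6-yl)[3-hydroxy-2-(3-methylbut-2-en-1-yl)phenyl]methanone | CC(C)=CCc1c(O)cccc1C(=O)c1cc2c(cc1O)OC(C)(C)C=C2 | target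

**Summary**
Total step count: 8. Longest linear sequence: 6 steps (steps 3 to 8, from compound 5).

Steps most likely to fail:

1. Step 7. The hindered tertiary alkoxide may be too slow to displace fluoride next to the ortho vinyl group, the base may move the prenyl double bond into conjugation, or the carbene may be diverted by cross-metathesis. The fallback sets out from 11. Hydroxide (KOH, DMSO/H2O, 60 °C) displaces the fluoride to give the phenol [5-ethenyl-4-hydroxy-2-(methoxymethoxy)phenyl][3-(methoxymethoxy)-2-(3-methylbut-2-en-1-yl)phenyl]methanone F1. Allylic etherification of F1 with tert-butyl 2-methylbut-3-en-2-yl carbonate (Pd(PPh3)4, THF, rt) should give the tertiary aryl ether 13, now isolated and purified. Ring-closing metathesis of pure 13 under the second-stage conditions of step 7 comes back to the route at 14.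

2. Step 2. Prenyl transfer may occur with allylic transposition, giving the branched 1,1-dimethylallyl isomer, and coupling at the doubly ortho-substituted bromide may be slow. The fallback sets out from 2. Stille coupling with allyltributylstannane (Pd(PPh3)4, toluene, 100 °C) gives 3-(methoxymethoxy)-2-(prop-2-en-1-yl)benzaldehyde F2 with no regiochemical ambiguity. Cross-metathesis of F2 with 2-methylbut-2-ene (second-generation Grubbs catalyst, CH2Cl2, 40 °C) turns allyl into prenyl and comes back to the route at 4.

3. Step 5. n-BuLi may add to the styrene, or the acidic ring hydrogen between fluorine and the MOM ether may be transferred to the aryllithium, followed by loss of LiF. The fallback sets out from 7. Miyaura borylation (B2pin2, Pd(dppf)Cl2, KOAc, dioxane, 80 °C) gives 2-[5-ethenyl-4-fluoro-2-(methoxymethoxy)phenyl]-4,4,5,5-tetramethyl-1,3,2-dioxaborolane F3. Rhodium-catalysed 1,2-addition of F3 to aldehyde 4 ([RhCl(cod)]2, KOH, dioxane/H2O, 60 °C) forms the carbinol without a strongly basic organometallic and comes back to the route at 10.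

**Further compounds**
F1 | step 7 | [5-ethenyl-4-hydroxy-2-(methoxymethoxy)phenyl][3-(methoxymethoxy)-2-(3-methylbut-2-en-1-yl)phenyl]methanone | O=C(c1cccc(OCOC)c1CC=C(C)C)c1cc(C=C)c(O)cc1OCOC
F2 | step 2 | 3-(methoxymethoxy)-2-(prop-2-en-1-yl)benzaldehyde | O=Cc1cccc(OCOC)c1CC=C
F3 | step 5 | 2-[5-ethenyl-4-fluoro-2-(methoxymethoxy)phenyl]-4,4,5,5-tetramethyl-1,3,2-dioxaborolane | C=Cc1cc(B2OC(C)(C)C(C)(C)O2)c(OCOC)cc1F
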